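Does the flask with 20 mM of initiator still run at 25 min, and how does the converted material divide between target and isomer?

| flask | starting material | solid reagent | initiator | remark | time |
|---|---|---|---|---|---|
| south-east | 0.40 M | 2 M | 10 mM | run made earlier |  |
| south | 0.40 M | 2 M | 15 mM | run made earlier |  |
| flask | 0.40 M | 2.00 M | 20 mM |  | 25 min |

- south-east (time / min: target / %, isomer of the product / %): 3.00: 6, 0; 6.00: 15, 1; 10.0: 24, 7; 12.0: 31, 9; 15.0: 34, 14; 20.0: 45, 24
- south (time / min: target / %, isomer of the product / %): 1.33: 3, 0; 4.00: 12, 0; 8.00: 20, 3; 10.0: 28, 7; 15.0: 34, 16; 20.0: 39, 21

(readings scatter by 1.5 percentage points)

- as a solid, counted per litre of solution: solid reagent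
- the earlier runs were read with a standard deviation of 1.5 percentage points
- at the start none of the solid reagent is in solution
- the reaction counts as stopped when no species that holds the starting material changes by six tenths of a point or more over the second half of the time

1. at 25 min, what has stopped the reaction, if anything has (for what has run out or reacted, a solid counts together with what of it has only dissolved) (forward and back rates have come level / all of the starting material has reacted / it is still moving / the partner has run out first)
2. target at 25 min, in percent of the starting material charged
3. isomer of the product at 25 min, in percent of the starting material charged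

Does the initiator set the pace? Target plus isomer stands lower in the south-east run than in the south run at 10.0 min, 31.0% against 35.0%. At 20.0 min it stands higher, 69.0% against 60.0%. The order flips, so the two runs are pooled.

Does the pace fall as starting material goes? Pooled to 20.0 min, the runs give F = 0.0129 M min⁻¹: the feed F, the mean amount of starting material turned into target plus isomer per litre and minute. Pooled to 10.0 min they give 0.0132 M min⁻¹. The pace is thus close to zero order in starting material, and using the mean for the curve costs about 1.9 percentage points at 25 min.

Does anything run out? In the flask, F gives 0.323 M by 25 min, less than the 0.40 M charged and less than the 2.00 M of solid. That is 80.6% converted, so the flask is still moving. Continuing the isomer's pooled gain from 15.0 min to 20.0 min gives 30.0% isomer and 50.6% target.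

The forecast also says it is still moving, reasoning that “the rate is close to zero order and independent of initiator”, but divides differently: 45% target (39% to 51%) and 34% isomer (28% to 40%).

The flask gives: it is still moving. Target stands at 49.5%. The isomer stands at 31.5%.

    initiator → 2 initiating radical (k = 0.0150 min⁻¹)
    starting material + initiating radical → chain carrier (k = 4.90 × 10⁵ L mol⁻¹ min⁻¹)
    partner + chain carrier → target + initiating radical (k = 43000 L mol⁻¹ s⁻¹)
    2 initiating radical → ended chains (k = 7.00 × 10⁶ L mol⁻¹ s⁻¹)
    target ⇌ isomer of the product (K = 2.30, k = 0.0540 min⁻¹)
    solid reagent ⇌ partner, rate k6*(cs6 - [partner]) while solid is left; crystals form when [partner] > cs6 (solubility = 0.360 M, k = 0.0360 min⁻¹)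

By 25 min the flask has made 0.324 M of target plus isomer, level with the 0.323 M from F and with the 0.324 M of partner consumed, solid and dissolved counted together, while dissolved partner stands at 4.22 × 10⁻⁷ M. In the neighbour charged with 0.68 M of starting material, F gives 47.4% converted by 25 min; that flask shows 29.1% target and 18.5% isomer, with 51% of its starting material left.

All runs stem from a simulated flask for substances that don't exist, noise included.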